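**Retrosynthetic overview**

- The target is cut at the ester between a bis-silylated left acid and a right diol (Yamaguchi esterification, then one fluoride deprotection). The two halves have opposite absolute configuration at the isopropyl-bearing carbon, so each has its own asymmetric entry.
- Right half: the hydroxylated cyclohexane is formed last, by contraction of the cycloheptane ring of an epoxy lactol. One base-catalysed Favorskii-type 1,2-shift contracts the carbocycle and at the same time enlarges the six-membered lactol to the seven-membered lactone.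
- Enabling feature: in the epoxy lactol the hemiketal carbon C-9a belongs to both the cycloheptane and the dihydropyranol ring and is bonded to the epoxide carbon C-9. Its bond to the ring-fusion carbon C-4a can lie anti to the C-9–O bond, and the symmetric bis(hydroxymethyl)alkene lets the lactol form without any alkene-geometry problem.
- The epoxy lactol comes from cycloheptane-1,3-dione: Stork–Danheiser enone, cross-conjugated dienone, asymmetric i-Pr2Zn addition with Cu(OTf)2/phosphoramidite, α-alkenylation with Pd2(dba)3/P(t-Bu)3, then reduction, directed epoxidation, oxidation and acetonide removal.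
- Left half from (R)-cryptone: vinyl addition/enol triflate, ozonolysis–bromo-Wittig, double Stille hydroxymethylation. Ring order: cycloheptenone → epoxide → dihydropyranol → (key step) cyclohexane + oxepinone; the left cyclohexene ring is made by aldol condensation.

Key step: step 12

Remark: the lactol made in step 11 is drawn as one hemiketal anomer; both anomers interconvert through the open hydroxy ketone, so that centre is not a stereochemical issue.
Remark: the enantiomer of each chiral catalyst (steps 5 and 16) is chosen to give the configurations drawn; the sense of induction is expected by analogy and both antipodes are commercial.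

**Route**

Step 1
Reactants: 1 (tributylstannyl)methanol
Product: 2 tributyl{[(4-methoxybenzyl)oxy]methyl}stannane
Conditions: NaH, 4-MeOC6H4CH2Cl, Bu4NI (cat.), THF/DMF, 0 °C → rt
Reagents that add atoms: 4-methoxybenzyl chloride COc1ccc(CCl)cc1
Why: Williamson etherification of the primary stannyl carbinol gives the α-alkoxymethylstannane needed for tin–lithium exchange; no stereocentre is formed.

Step 2
Reactants: 3 cycloheptane-1,3-dione
Product: 4 3-(2-methylpropoxy)cyclohept-2-en-1-one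
Conditions: i-BuOH, TsOH·H2O (cat.), toluene, reflux, Dean–Stark
Reagents that add atoms: 2-methylpropan-1-ol CC(C)CO
Why: Acid-catalysed condensation of the cyclic 1,3-diketone with the alcohol under azeotropic water removal gives the vinylogous ester for a Stork–Danheiser transposition.

Step 3
Reactants: 2 tributyl{[(4-methoxybenzyl)oxy]methyl}stannane; 4 3-(2-methylpropoxy)cyclohept-2-en-1-one
Product: 7 3-{[(4-methoxybenzyl)oxy]methyl}cyclohept-2-en-1-one, via alkoxymethyllithium 5 (not isolated), via lithium carbinolate 6 (not isolated)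
Conditions: 2, n-BuLi, THF, −78 °C; then 4, −78 → 0 °C; then 1 M HCl, rt
Reagents that add atoms: water O
Why: Tin–lithium exchange gives the α-alkoxymethyllithium, which adds 1,2 to the vinylogous ester, and acid hydrolysis with loss of isobutanol delivers the transposed 3-substituted enone (Stork–Danheiser sequence).

Step 4
Reactants: 7 3-{[(4-methoxybenzyl)oxy]methyl}cyclohept-2-en-1-one
Product: 9 3-{[(4-methoxybenzyl)oxy]methyl}cyclohepta-2,6-dien-1-one, via silyl dienol ether 8 (not isolated)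
Conditions: LiN(i-Pr)2, THF, −78 °C; Me3SiCl; then Pd(OAc)2 (1.05 equiv), MeCN, rt
Reagents that add atoms: none
Why: Kinetic α′-deprotonation/silylation followed by Saegusa–Ito dehydrogenation with Pd(OAc)2 should introduce the C6–C7 double bond regiospecifically and give the achiral cross-conjugated dienone.

Step 5
Reactants: 9 3-{[(4-methoxybenzyl)oxy]methyl}cyclohepta-2,6-dien-1-one
Product: 11 {[(7S)-7-isopropyl-4-{[(4-methoxybenzyl)oxy]methyl}cyclohepta-1,3-dien-2-yl]oxy}trimethylsilane, via i-PrZn enolate 10 (not isolated)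
Conditions: i-Pr2Zn (1.5 equiv), Cu(OTf)2 (2 mol %), (R,S,S)-binaphthol bis(1-phenylethyl)amine phosphoramidite (4 mol %), toluene, −30 °C; then Me3SiOTf, −30 → 0 °C
Reagents that add atoms: diisopropylzinc CC(C)[Zn]C(C)C; trimethylsilyl trifluoromethanesulfonate C[Si](C)(C)OS(=O)(=O)C(F)(F)F
Why: Asymmetric conjugate addition of the dialkylzinc with Cu(OTf)2 and the chiral phosphoramidite should go only to the unsubstituted β-carbon (the β,β-disubstituted terminus is unreactive), the ligand setting the isopropyl-bearing stereocentre, and O-silylation of the zinc enolate fixes the enolate regiochemistry.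

Step 6
Reactants: 12 2,2-dimethyl-1,3-dioxan-5-one
Product: 13 5-(bromomethylidene)-2,2-dimethyl-1,3-dioxane
Conditions: Ph3P+CH2Br Br−, KOt-Bu, THF, −78 °C → rt
Reagents that add atoms: (bromomethyl)triphenylphosphonium bromide [Br-].BrC[P+](c1ccccc1)(c1ccccc1)c1ccccc1
Why: Wittig bromomethylenation of the symmetrical ketone gives the alkenyl bromide; the two ring arms are identical, so no alkene geometry arises.

Step 7
Reactants: 11 {[(7S)-7-isopropyl-4-{[(4-methoxybenzyl)oxy]methyl}cyclohepta-1,3-dien-2-yl]oxy}trimethylsilane; 13 5-(bromomethylidene)-2,2-dimethyl-1,3-dioxane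
Product: 15 (6S,7R)-7-[(2,2-dimethyl-1,3-dioxan-5-ylidene)methyl]-6-isopropyl-3-{[(4-methoxybenzyl)oxy]methyl}cyclohept-2-en-1-one, via Bu3Sn enolate 14 (not isolated)
Conditions: Pd2(dba)3 (2.5 mol %), P(t-Bu)3 (10 mol %), Bu3SnF (1.2 equiv), toluene, 70 °C
Reagents that add atoms: none
Why: Fluoride-induced silicon-to-tin exchange gives the tin enolate, which undergoes α-alkenylation of a ketone enolate equivalent with the alkenyl bromide under Pd2(dba)3/P(t-Bu)3 without strong base; C–C bond formation on the enolate face anti to the neighbouring isopropyl group should give the 6,7-trans ketone.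

Step 8
Reactants: 15 (6S,7R)-7-[(2,2-dimethyl-1,3-dioxan-5-ylidene)methyl]-6-isopropyl-3-{[(4-methoxybenzyl)oxy]methyl}cyclohept-2-en-1-one
Product: 16 (1S,6S,7R)-7-[(2,2-dimethyl-1,3-dioxan-5-ylidene)methyl]-6-isopropyl-3-{[(4-methoxybenzyl)oxy]methyl}cyclohept-2-en-1-ol
Conditions: LiBH(s-Bu)3, THF, −78 °C; H2O
Reagents that add atoms: none
Why: 1,2-Reduction of the β,β-disubstituted enone by the bulky borohydride under steric approach control, with hydride arriving anti to the C7 alkenyl group, should give the alcohol cis to that group.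

Step 9
Reactants: 16 (1S,6S,7R)-7-[(2,2-dimethyl-1,3-dioxan-5-ylidene)methyl]-6-isopropyl-3-{[(4-methoxybenzyl)oxy]methyl}cyclohept-2-en-1-ol
Product: 17 (1S,2S,3R,4S,7S)-3-[(2,2-dimethyl-1,3-dioxan-5-ylidene)methyl]-4-isopropyl-7-{[(4-methoxybenzyl)oxy]methyl}-8-oxabicyclo[5.1.0]octan-2-ol
Conditions: VO(acac)2 (5 mol %), t-BuOOH (decane), CH2Cl2, 0 °C → rt
Reagents that add atoms: tert-butyl hydroperoxide CC(C)(C)OO
Why: Hydroxyl-directed epoxidation with VO(acac)2/t-BuOOH delivers oxygen syn to the allylic hydroxyl of the cycloheptenol, setting both epoxide centres, and is much faster than reaction at the merely homoallylic side-chain alkene.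

Step 10
Reactants: 17 (1S,2S,3R,4S,7S)-3-[(2,2-dimethyl-1,3-dioxan-5-ylidene)methyl]-4-isopropyl-7-{[(4-methoxybenzyl)oxy]methyl}-8-oxabicyclo[5.1.0]octan-2-ol
Product: 18 (1R,3R,4S,7S)-3-[(2,2-dimethyl-1,3-dioxan-5-ylidene)methyl]-4-isopropyl-7-{[(4-methoxybenzyl)oxy]methyl}-8-oxabicyclo[5.1.0]octan-2-one
Conditions: Dess–Martin periodinane, NaHCO3, CH2Cl2, 0 °C → rt
Reagents that add atoms: none
Why: Buffered Dess–Martin oxidation of the secondary alcohol gives the α,β-epoxy ketone without epimerising the α′-centre or touching the epoxide.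

Step 11
Reactants: 18 (1R,3R,4S,7S)-3-[(2,2-dimethyl-1,3-dioxan-5-ylidene)methyl]-4-isopropyl-7-{[(4-methoxybenzyl)oxy]methyl}-8-oxabicyclo[5.1.0]octan-2-one
Product: 20 8,9-epoxy-3-(hydroxymethyl)-5-isopropyl-8-{[(4-methoxybenzyl)oxy]methyl}-2,4a,5,6,7,8,9,9a-octahydrocyclohepta[b]pyran-9a-ol (lactol), via dihydroxy ketone 19 (not isolated)
Conditions: AcOH/THF/H2O (3:1:1), 40 °C
Reagents that add atoms: none
Why: Mild acetal hydrolysis frees the diol, and only the hydroxymethyl group cis to the ring across the trisubstituted alkene can reach the ketone, so 6-exo-trig hemiketalisation should give the lactol, which differentiates the two CH2OH groups and masks the ketone.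

Step 12
Reactants: 20 8,9-epoxy-3-(hydroxymethyl)-5-isopropyl-8-{[(4-methoxybenzyl)oxy]methyl}-2,4a,5,6,7,8,9,9a-octahydrocyclohepta[b]pyran-9a-ol
Product: 21 (5aR,6S,9R,9aS)-9-hydroxy-4-(hydroxymethyl)-6-isopropyl-9-{[(4-methoxybenzyl)oxy]methyl}-5a,6,7,8,9,9a-hexahydro-2-benzoxepin-1(3H)-one
Conditions: LiOt-Bu (0.2 equiv), THF, 0 °C → rt; AcOH quench
Reagents that add atoms: none
Why: Proposed new method: the lithium alkoxide of the hemiketal carbon C-9a of 20 should undergo a semibenzilic 1,2-shift in which the C-9a–C-4a bond, brought close to antiperiplanar to the C-9–O epoxide bond by the flexible seven-membered ring, migrates to C-9 while the hemiketal collapses to the lactone carbonyl and the epoxide opens to the tertiary alkoxide; that alkoxide is reprotonated by the next molecule of 20, so catalytic base suffices. The closest known reaction type is the base-induced Favorskii-type (quasi-Favorskii) ring contraction of cyclic α,β-epoxy ketones to β-hydroxy acids, run here through an internal hemiketal instead of a hydroxide adduct. Both rings of 21 arise from this single shift and not from an end-on cyclisation: the cyclohexane by contraction of the cycloheptane (intramolecular displacement at the epoxide carbon, formally 3-exo-tet) and the oxepinone by one-atom enlargement of the dihydropyranol. C-9a of 21 is set by inversion at the former epoxide carbon, C-9 keeps the configuration fixed in step 9 because its C–O bond is not touched, and the migrating carbon (C-5a of 21) retains its configuration, which together give the cis-fused lactone with the carbonyl carbon cis to the tertiary hydroxyl. The step needs C–C migration to win over epoxide opening at the tertiary carbon, Payne-type oxygen migration, enolisation and retro-aldol cleavage: base-only activation avoids a cation at the tertiary epoxide carbon, the lactol masks the ketone so C-4a cannot enolise, a Payne isomer can revert whereas lactone formation is irreversible, and catalytic base keeps the β-alkoxy lactone concentration low.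

Step 13
Reactants: 21 (5aR,6S,9R,9aS)-9-hydroxy-4-(hydroxymethyl)-6-isopropyl-9-{[(4-methoxybenzyl)oxy]methyl}-5a,6,7,8,9,9a-hexahydro-2-benzoxepin-1(3H)-one
Product: 23 (5aR,6S,9R,9aS)-9-hydroxy-6-isopropyl-9-{[(4-methoxybenzyl)oxy]methyl}-1-oxo-1,3,5a,6,7,8,9,9a-octahydro-2-benzoxepine-4-carboxylic acid, via enal 22 (not isolated)
Conditions: TEMPO (10 mol %), PhI(OAc)2, CH2Cl2, rt; then t-BuOH/H2O, 2-methylbut-2-ene, NaH2PO4, NaClO2, 0 °C → rt
Reagents that add atoms: sodium chlorite [Na+].[O-]Cl=O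
Why: Oxoammonium oxidation takes only the primary allylic alcohol (the tertiary alcohol is inert) to the enal, and Pinnick oxidation in the same flask gives the acid.

Step 14
Reactants: 23 (5aR,6S,9R,9aS)-9-hydroxy-6-isopropyl-9-{[(4-methoxybenzyl)oxy]methyl}-1-oxo-1,3,5a,6,7,8,9,9a-octahydro-2-benzoxepine-4-carboxylic acid
Product: 24 2-(trimethylsilyl)ethyl (5aR,6S,9R,9aS)-9-hydroxy-6-isopropyl-9-{[(4-methoxybenzyl)oxy]methyl}-1-oxo-1,3,5a,6,7,8,9,9a-octahydro-2-benzoxepine-4-carboxylate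
Conditions: Me3SiCH2CH2OH, EDC·HCl, DMAP, CH2Cl2, rt
Reagents that add atoms: 2-(trimethylsilyl)ethanol C[Si](C)(C)CCO
Why: Steglich esterification masks the acid as a fluoride-labile ester; the hindered tertiary alcohol is not acylated.

Step 15
Reactants: 24 2-(trimethylsilyl)ethyl (5aR,6S,9R,9aS)-9-hydroxy-6-isopropyl-9-{[(4-methoxybenzyl)oxy]methyl}-1-oxo-1,3,5a,6,7,8,9,9a-octahydro-2-benzoxepine-4-carboxylate
Product: 25 2-(trimethylsilyl)ethyl (5aR,6S,9R,9aS)-9-hydroxy-9-(hydroxymethyl)-6-isopropyl-1-oxo-1,3,5a,6,7,8,9,9a-octahydro-2-benzoxepine-4-carboxylate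
Conditions: DDQ, CH2Cl2/pH 7 buffer (10:1), 0 °C → rt
Reagents that add atoms: none
Why: Oxidative cleavage of the 4-methoxybenzyl ether in wet solvent frees the primary alcohol; translactonisation to a γ-lactone is disfavoured because the CH2OH group is trans to the lactone carbonyl carbon.

Step 16
Reactants: 26 3-methylbutanal; 27 but-3-en-2-one
Product: 28 (2R)-2-isopropyl-5-oxohexanal
Conditions: (R)-2-(methoxydiphenylmethyl)pyrrolidine (5 mol %), ethyl 3,4-dihydroxybenzoate (20 mol %), neat, 4 °C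
Reagents that add atoms: none
Why: Enamine-catalysed Michael addition of the aldehyde to the enone, in which the diarylmethyl group shields one enamine face, should set the α-stereocentre (R expected with the (R)-catalyst).

Step 17
Reactants: 28 (2R)-2-isopropyl-5-oxohexanal
Product: 29 (4R)-4-isopropylcyclohex-2-en-1-one ((R)-cryptone)
Conditions: LiOH (cat.), i-PrOH, rt
Reagents that add atoms: none
Why: Intramolecular aldol condensation of the methyl ketone onto the aldehyde closes the cyclohexenone under mild base, which should leave the γ-stereocentre intact.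

Step 18
Reactants: 30 methyl (triphenylphosphoranylidene)acetate
Product: 31 methyl bromo(triphenylphosphoranylidene)acetate
Conditions: N-bromosuccinimide, CH2Cl2, −20 °C → rt
Reagents that add atoms: N-bromosuccinimide O=C1CCC(=O)N1Br
Why: Electrophilic bromination of the stabilised ylide, with succinimide anion as the internal base, gives the isolable bromo ylide.

Step 19
Reactants: 29 (4R)-4-isopropylcyclohex-2-en-1-one
Product: 33 (3R,4R)-3-ethenyl-4-isopropylcyclohex-1-en-1-yl trifluoromethanesulfonate, via BrMg enolate 32 (not isolated)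
Conditions: CH2=CHMgBr, CuBr·SMe2 (10 mol %), THF, −78 °C; then N-(5-chloro-2-pyridyl)bis(trifluoromethanesulfonimide), −78 °C → rt
Reagents that add atoms: vinylmagnesium bromide C=C[Mg]Br; N-(5-chloro-2-pyridyl)bis(trifluoromethanesulfonimide) O=S(=O)(N(c1ccc(Cl)cn1)S(=O)(=O)C(F)(F)F)C(F)(F)F
Why: Conjugate addition of the vinyl Grignard reagent with CuBr·SMe2 anti to the C4 isopropyl group sets C3 (trans), and O-triflation of the regiodefined enolate fixes the position of the ring double bond.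

Step 20
Reactants: 33 (3R,4R)-3-ethenyl-4-isopropylcyclohex-1-en-1-yl trifluoromethanesulfonate; 31 methyl bromo(triphenylphosphoranylidene)acetate
Product: 35 methyl (2Z)-2-bromo-3-[(1R,6R)-6-isopropyl-3-{[(trifluoromethyl)sulfonyl]oxy}cyclohex-2-en-1-yl]prop-2-enoate, via aldehyde 34 (not isolated)
Conditions: O3, CH2Cl2, −78 °C; PPh3, −78 °C → rt; then 31, CH2Cl2, rt
Reagents that add atoms: none
Why: Ozonolysis cleaves the electron-rich vinyl group in preference to the electron-poor enol triflate, and neutral in-situ Wittig olefination of the sensitive aldehyde with the stabilised bromo ylide should give the (Z)-α-bromo enoate (ester trans to the ring) without epimerising the α-centre.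

Step 21
Reactants: 35 methyl (2Z)-2-bromo-3-[(1R,6R)-6-isopropyl-3-{[(trifluoromethyl)sulfonyl]oxy}cyclohex-2-en-1-yl]prop-2-enoate; 1 (tributylstannyl)methanol
Product: 36 methyl (2E)-2-(hydroxymethyl)-3-[(1R,6R)-3-(hydroxymethyl)-6-isopropylcyclohex-2-en-1-yl]prop-2-enoate
Conditions: 1 (2.6 equiv), Pd(PPh3)4 (10 mol %), LiCl, 1,4-dioxane, 95 °C
Reagents that add atoms: none
Why: Double Stille hydroxymethylation with Pd(PPh3)4 replaces both the alkenyl triflate and the alkenyl bromide by CH2OH with retention of alkene geometry, so the side-chain CH2OH ends up cis to the ring.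

Step 22
Reactants: 36 methyl (2E)-2-(hydroxymethyl)-3-[(1R,6R)-3-(hydroxymethyl)-6-isopropylcyclohex-2-en-1-yl]prop-2-enoate
Product: 37 methyl (2E)-2-({[tert-butyl(dimethyl)silyl]oxy}methyl)-3-[(1R,6R)-3-({[tert-butyl(dimethyl)silyl]oxy}methyl)-6-isopropylcyclohex-2-en-1-yl]prop-2-enoate
Conditions: t-BuMe2SiCl, imidazole, DMF, rt
Reagents that add atoms: tert-butyldimethylsilyl chloride CC(C)(C)[Si](C)(C)Cl
Why: Standard silylation protects both primary allylic alcohols so that only the right-half alcohol can be acylated later.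

Step 23
Reactants: 37 methyl (2E)-2-({[tert-butyl(dimethyl)silyl]oxy}methyl)-3-[(1R,6R)-3-({[tert-butyl(dimethyl)silyl]oxy}methyl)-6-isopropylcyclohex-2-en-1-yl]prop-2-enoate
Product: 38 (2E)-2-({[tert-butyl(dimethyl)silyl]oxy}methyl)-3-[(1R,6R)-3-({[tert-butyl(dimethyl)silyl]oxy}methyl)-6-isopropylcyclohex-2-en-1-yl]prop-2-enoic acid
Conditions: LiOH·H2O, THF/MeOH/H2O, rt → 40 °C; then aq. HCl to pH 4
Reagents that add atoms: lithium hydroxide [Li+].[OH-]
Why: Saponification of the methyl ester under conditions that primary silyl ethers tolerate gives the acid without moving the conjugated double bond.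

Step 24
Reactants: 38 (2E)-2-({[tert-butyl(dimethyl)silyl]oxy}methyl)-3-[(1R,6R)-3-({[tert-butyl(dimethyl)silyl]oxy}methyl)-6-isopropylcyclohex-2-en-1-yl]prop-2-enoic acid; 25 2-(trimethylsilyl)ethyl (5aR,6S,9R,9aS)-9-hydroxy-9-(hydroxymethyl)-6-isopropyl-1-oxo-1,3,5a,6,7,8,9,9a-octahydro-2-benzoxepine-4-carboxylate
Product: 40 2-(trimethylsilyl)ethyl (5aR,6S,9R,9aS)-9-({[(2E)-2-({[tert-butyl(dimethyl)silyl]oxy}methyl)-3-[(1R,6R)-3-({[tert-butyl(dimethyl)silyl]oxy}methyl)-6-isopropylcyclohex-2-en-1-yl]prop-2-enoyl]oxy}methyl)-9-hydroxy-6-isopropyl-1-oxo-1,3,5a,6,7,8,9,9a-octahydro-2-benzoxepine-4-carboxylate, via mixed anhydride 39 (not isolated)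
Conditions: 2,4,6-Cl3C6H2COCl, Et3N, toluene, rt; then 25, DMAP, rt
Reagents that add atoms: none
Why: Yamaguchi esterification through the mixed anhydride acylates the primary hydroxyl of the diol chemoselectively, the tertiary hydroxyl being too hindered.

Step 25
Reactants: 40 2-(trimethylsilyl)ethyl (5aR,6S,9R,9aS)-9-({[(2E)-2-({[tert-butyl(dimethyl)silyl]oxy}methyl)-3-[(1R,6R)-3-({[tert-butyl(dimethyl)silyl]oxy}methyl)-6-isopropylcyclohex-2-en-1-yl]prop-2-enoyl]oxy}methyl)-9-hydroxy-6-isopropyl-1-oxo-1,3,5a,6,7,8,9,9a-octahydro-2-benzoxepine-4-carboxylate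
Product: 41 (5aR,6S,9R,9aS)-9-hydroxy-9-({[(2E)-2-(hydroxymethyl)-3-[(1R,6R)-3-(hydroxymethyl)-6-isopropylcyclohex-2-en-1-yl]prop-2-enoyl]oxy}methyl)-6-isopropyl-1-oxo-1,3,5a,6,7,8,9,9a-octahydro-2-benzoxepine-4-carboxylic acid (CNP0361406.3)
Conditions: Bu4NF, AcOH, THF, 0 °C → rt
Reagents that add atoms: none
Why: Buffered fluoride cleaves both silyl ethers and, by β-elimination, the 2-(trimethylsilyl)ethyl ester in one global deprotection that should leave the lactone, the acrylate ester and all stereocentres untouched.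

**Compound list**

1 | (tributylstannyl)methanol | CCCC[Sn](CCCC)(CCCC)CO | starting material
2 | tributyl{[(4-methoxybenzyl)oxy]methyl}stannane | CCCC[Sn](CCCC)(CCCC)COCc1ccc(OC)cc1 | intermediate
3 | cycloheptane-1,3-dione | O=C1CCCCC(=O)C1 | starting material
4 | 3-(2-methylpropoxy)cyclohept-2-en-1-one | CC(C)COC1=CC(=O)CCCC1 | intermediate
5 | {[(4-methoxybenzyl)oxy]methyl}lithium | [Li]COCc1ccc(OC)cc1 | intermediate (not isolated)
6 | lithium 3-(2-methylpropoxy)-1-{[(4-methoxybenzyl)oxy]methyl}cyclohept-2-en-1-olate (racemic) | CC(C)COC1=CC(O[Li])(COCc2ccc(OC)cc2)CCCC1 | intermediate (not isolated)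
7 | 3-{[(4-methoxybenzyl)oxy]methyl}cyclohept-2-en-1-one | O=C1C=C(COCc2ccc(OC)cc2)CCCC1 | intermediate
8 | {[4-{[(4-methoxybenzyl)oxy]methyl}cyclohepta-1,3-dien-2-yl]oxy}trimethylsilane | C[Si](C)(C)OC1=CCCCC(COCc2ccc(OC)cc2)=C1 | intermediate (not isolated)
9 | 3-{[(4-methoxybenzyl)oxy]methyl}cyclohepta-2,6-dien-1-one | O=C1C=C(COCc2ccc(OC)cc2)CCC=C1 | intermediate
10 | isopropylzinc (7S)-7-isopropyl-4-{[(4-methoxybenzyl)oxy]methyl}cyclohepta-1,3-dien-2-olate | CC(C)[Zn]OC1=C[C@H](C(C)C)CCC(COCc2ccc(OC)cc2)=C1 | intermediate (not isolated)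
11 | {[(7S)-7-isopropyl-4-{[(4-methoxybenzyl)oxy]methyl}cyclohepta-1,3-dien-2-yl]oxy}trimethylsilane | C[Si](C)(C)OC1=C[C@H](C(C)C)CCC(COCc2ccc(OC)cc2)=C1 | intermediate
12 | 2,2-dimethyl-1,3-dioxan-5-one | CC1(C)OCC(=O)CO1 | starting material
13 | 5-(bromomethylidene)-2,2-dimethyl-1,3-dioxane | CC1(C)OCC(=CBr)CO1 | intermediate
14 | tributyl{[(7S)-7-isopropyl-4-{[(4-methoxybenzyl)oxy]methyl}cyclohepta-1,3-dien-2-yl]oxy}stannane | CCCC[Sn](CCCC)(CCCC)OC1=C[C@H](C(C)C)CCC(COCc2ccc(OC)cc2)=C1 | intermediate (not isolated)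
15 | (6S,7R)-7-[(2,2-dimethyl-1,3-dioxan-5-ylidene)methyl]-6-isopropyl-3-{[(4-methoxybenzyl)oxy]methyl}cyclohept-2-en-1-one (isopropyl and alkenyl trans) | O=C1C=C(COCc2ccc(OC)cc2)CC[C@@H](C(C)C)[C@@H]1C=C1COC(C)(C)OC1 | intermediate
16 | (1S,6S,7R)-7-[(2,2-dimethyl-1,3-dioxan-5-ylidene)methyl]-6-isopropyl-3-{[(4-methoxybenzyl)oxy]methyl}cyclohept-2-en-1-ol (OH cis to alkenyl) | O[C@@H]1C=C(COCc2ccc(OC)cc2)CC[C@@H](C(C)C)[C@@H]1C=C1COC(C)(C)OC1 | intermediate
17 | (1S,2S,3R,4S,7S)-3-[(2,2-dimethyl-1,3-dioxan-5-ylidene)methyl]-4-isopropyl-7-{[(4-methoxybenzyl)oxy]methyl}-8-oxabicyclo[5.1.0]octan-2-ol (epoxide syn to OH) | O[C@@H]1[C@@H]2O[C@]2(COCc3ccc(OC)cc3)CC[C@@H](C(C)C)[C@@H]1C=C1COC(C)(C)OC1 | intermediate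
18 | (1R,3R,4S,7S)-3-[(2,2-dimethyl-1,3-dioxan-5-ylidene)methyl]-4-isopropyl-7-{[(4-methoxybenzyl)oxy]methyl}-8-oxabicyclo[5.1.0]octan-2-one | O=C1[C@@H]2O[C@]2(COCc3ccc(OC)cc3)CC[C@@H](C(C)C)[C@@H]1C=C1COC(C)(C)OC1 | intermediate
19 | (1R,3R,4S,7S)-3-[3-hydroxy-2-(hydroxymethyl)prop-1-en-1-yl]-4-isopropyl-7-{[(4-methoxybenzyl)oxy]methyl}-8-oxabicyclo[5.1.0]octan-2-one | O=C1[C@@H]2O[C@]2(COCc3ccc(OC)cc3)CC[C@@H](C(C)C)[C@@H]1C=C(CO)CO | intermediate (not isolated)
20 | 8,9-epoxy-3-(hydroxymethyl)-5-isopropyl-8-{[(4-methoxybenzyl)oxy]methyl}-2,4a,5,6,7,8,9,9a-octahydrocyclohepta[b]pyran-9a-ol (lactol of 19; epoxide cis to the C4a–C4 bond and trans to isopropyl; one anomer drawn) | O[C@]12OCC(CO)=C[C@H]1[C@H](C(C)C)CC[C@@]1(COCc3ccc(OC)cc3)O[C@@H]21 | intermediate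
21 | (5aR,6S,9R,9aS)-9-hydroxy-4-(hydroxymethyl)-6-isopropyl-9-{[(4-methoxybenzyl)oxy]methyl}-5a,6,7,8,9,9a-hexahydro-2-benzoxepin-1(3H)-one | COc1ccc(COC[C@@]2(O)CC[C@@H](C(C)C)[C@@H]3C=C(CO)COC(=O)[C@@H]32)cc1 | intermediate
22 | (5aR,6S,9R,9aS)-9-hydroxy-6-isopropyl-9-{[(4-methoxybenzyl)oxy]methyl}-1-oxo-1,3,5a,6,7,8,9,9a-octahydro-2-benzoxepine-4-carbaldehyde | COc1ccc(COC[C@@]2(O)CC[C@@H](C(C)C)[C@@H]3C=C(C=O)COC(=O)[C@@H]32)cc1 | intermediate (not isolated)
23 | (5aR,6S,9R,9aS)-9-hydroxy-6-isopropyl-9-{[(4-methoxybenzyl)oxy]methyl}-1-oxo-1,3,5a,6,7,8,9,9a-octahydro-2-benzoxepine-4-carboxylic acid | COc1ccc(COC[C@@]2(O)CC[C@@H](C(C)C)[C@@H]3C=C(C(=O)O)COC(=O)[C@@H]32)cc1 | intermediate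
24 | 2-(trimethylsilyl)ethyl (5aR,6S,9R,9aS)-9-hydroxy-6-isopropyl-9-{[(4-methoxybenzyl)oxy]methyl}-1-oxo-1,3,5a,6,7,8,9,9a-octahydro-2-benzoxepine-4-carboxylate | COc1ccc(COC[C@@]2(O)CC[C@@H](C(C)C)[C@@H]3C=C(C(=O)OCC[Si](C)(C)C)COC(=O)[C@@H]32)cc1 | intermediate
25 | 2-(trimethylsilyl)ethyl (5aR,6S,9R,9aS)-9-hydroxy-9-(hydroxymethyl)-6-isopropyl-1-oxo-1,3,5a,6,7,8,9,9a-octahydro-2-benzoxepine-4-carboxylate | OC[C@@]1(O)CC[C@@H](C(C)C)[C@@H]2C=C(C(=O)OCC[Si](C)(C)C)COC(=O)[C@@H]21 | intermediate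
26 | 3-methylbutanal | CC(C)CC=O | starting material
27 | but-3-en-2-one | CC(=O)C=C | starting material
28 | (2R)-2-isopropyl-5-oxohexanal | CC(=O)CC[C@@H](C=O)C(C)C | intermediate
29 | (4R)-4-isopropylcyclohex-2-en-1-one | CC(C)[C@H]1CCC(=O)C=C1 | intermediate
30 | methyl (triphenylphosphoranylidene)acetate | COC(=O)C=P(c1ccccc1)(c1ccccc1)c1ccccc1 | starting material
31 | methyl bromo(triphenylphosphoranylidene)acetate | COC(=O)C(Br)=P(c1ccccc1)(c1ccccc1)c1ccccc1 | intermediate
32 | bromomagnesium (3R,4R)-3-ethenyl-4-isopropylcyclohex-1-en-1-olate | CC(C)[C@H]1CCC(O[Mg]Br)=C[C@@H]1C=C | intermediate (not isolated)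
33 | (3R,4R)-3-ethenyl-4-isopropylcyclohex-1-en-1-yl trifluoromethanesulfonate (vinyl and isopropyl trans) | CC(C)[C@H]1CCC(OS(=O)(=O)C(F)(F)F)=C[C@@H]1C=C | intermediate
34 | (3R,4R)-3-formyl-4-isopropylcyclohex-1-en-1-yl trifluoromethanesulfonate | CC(C)[C@H]1CCC(OS(=O)(=O)C(F)(F)F)=C[C@@H]1C=O | intermediate (not isolated)
35 | methyl (2Z)-2-bromo-3-[(1R,6R)-6-isopropyl-3-{[(trifluoromethyl)sulfonyl]oxy}cyclohex-2-en-1-yl]prop-2-enoate | CC(C)[C@H]1CCC(OS(=O)(=O)C(F)(F)F)=C[C@@H]1/C=C(\Br)C(=O)OC | intermediate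
36 | methyl (2E)-2-(hydroxymethyl)-3-[(1R,6R)-3-(hydroxymethyl)-6-isopropylcyclohex-2-en-1-yl]prop-2-enoate | CC(C)[C@H]1CCC(CO)=C[C@@H]1/C=C(\CO)C(=O)OC | intermediate
37 | methyl (2E)-2-({[tert-butyl(dimethyl)silyl]oxy}methyl)-3-[(1R,6R)-3-({[tert-butyl(dimethyl)silyl]oxy}methyl)-6-isopropylcyclohex-2-en-1-yl]prop-2-enoate | CC(C)[C@H]1CCC(CO[Si](C)(C)C(C)(C)C)=C[C@@H]1/C=C(\CO[Si](C)(C)C(C)(C)C)C(=O)OC | intermediate
38 | (2E)-2-({[tert-butyl(dimethyl)silyl]oxy}methyl)-3-[(1R,6R)-3-({[tert-butyl(dimethyl)silyl]oxy}methyl)-6-isopropylcyclohex-2-en-1-yl]prop-2-enoic acid | CC(C)[C@H]1CCC(CO[Si](C)(C)C(C)(C)C)=C[C@@H]1/C=C(\CO[Si](C)(C)C(C)(C)C)C(=O)O | intermediate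
39 | mixed anhydride of 38 with 2,4,6-trichlorobenzoic acid | CC(C)[C@H]1CCC(CO[Si](C)(C)C(C)(C)C)=C[C@@H]1/C=C(\CO[Si](C)(C)C(C)(C)C)C(=O)OC(=O)c1c(Cl)cc(Cl)cc1Cl | intermediate (not isolated)
40 | 2-(trimethylsilyl)ethyl (5aR,6S,9R,9aS)-9-({[(2E)-2-({[tert-butyl(dimethyl)silyl]oxy}methyl)-3-[(1R,6R)-3-({[tert-butyl(dimethyl)silyl]oxy}methyl)-6-isopropylcyclohex-2-en-1-yl]prop-2-enoyl]oxy}methyl)-9-hydroxy-6-isopropyl-1-oxo-1,3,5a,6,7,8,9,9a-octahydro-2-benzoxepine-4-carboxylate | CC(C)[C@H]1CCC(CO[Si](C)(C)C(C)(C)C)=C[C@@H]1/C=C(\CO[Si](C)(C)C(C)(C)C)C(=O)OC[C@@]1(O)CC[C@@H](C(C)C)[C@@H]2C=C(C(=O)OCC[Si](C)(C)C)COC(=O)[C@@H]21 | intermediate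
41 | (5aR,6S,9R,9aS)-9-hydroxy-9-({[(2E)-2-(hydroxymethyl)-3-[(1R,6R)-3-(hydroxymethyl)-6-isopropylcyclohex-2-en-1-yl]prop-2-enoyl]oxy}methyl)-6-isopropyl-1-oxo-1,3,5a,6,7,8,9,9a-octahydro-2-benzoxepine-4-carboxylic acid | CC(C)[C@H]1CCC(CO)=C[C@@H]1/C=C(\CO)C(=O)OC[C@@]1(O)CC[C@@H](C(C)C)[C@@H]2C=C(C(=O)O)COC(=O)[C@@H]21 | target

**Step count and risks**

Total step count: 25. Longest linear sequence: 15 steps (steps 2–5, 7–15, 24 and 25).

Steps most likely to fail:

1. Step 12 (proposed new method). What may go wrong: ring-opening of the lactol to the hydroxy ketone followed by enolisation and a cyclopropanone-type pathway that scrambles the alkenyl-bearing centre, unproductive Payne-type oxygen migration, or retro-aldol cleavage of the tertiary alkoxide product. The fallback uses the known alkali-induced Favorskii-type ring contraction of an α,β-epoxy ketone with hydroxide as external nucleophile and sets out from 18. Aqueous NaOH in 1,4-dioxane should give (1S,2R,5S,6R)-6-[(2,2-dimethyl-1,3-dioxan-5-ylidene)methyl]-2-hydroxy-5-isopropyl-2-{[(4-methoxybenzyl)oxy]methyl}cyclohexane-1-carboxylic acid F1. Acetonide removal with AcOH/H2O gives (1S,2R,5S,6R)-2-hydroxy-6-[3-hydroxy-2-(hydroxymethyl)prop-1-en-1-yl]-5-isopropyl-2-{[(4-methoxybenzyl)oxy]methyl}cyclohexane-1-carboxylic acid F2. Lactonisation with 2-methyl-6-nitrobenzoic anhydride, Et3N and DMAP at high dilution engages the only hydroxymethyl group that can reach the carboxyl and comes back to the route at 21.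

2. Step 7. What may go wrong: slow oxidative addition or transmetalation with the trisubstituted bromoalkene, protodestannylation of the tin enolate back to the ketone, or migration of the new double bond into conjugation with the ketone. The fallback builds the same bond by cross-coupling on an sp2 carbon and sets out from 9. I2/pyridine α-iodination gives 2-iodo-6-{[(4-methoxybenzyl)oxy]methyl}cyclohepta-2,6-dien-1-one F5. Separately, 13 is converted with bis(pinacolato)diboron, PdCl2(dppf) and KOAc into 2-[(2,2-dimethyl-1,3-dioxan-5-ylidene)methyl]-4,4,5,5-tetramethyl-1,3,2-dioxaborolane F6. Suzuki coupling (Pd(PPh3)4, K3PO4) gives 2-[(2,2-dimethyl-1,3-dioxan-5-ylidene)methyl]-6-{[(4-methoxybenzyl)oxy]methyl}cyclohepta-2,6-dien-1-one F7. Conjugate addition of i-Pr2Zn with Cu(OTf)2 and the same phosphoramidite, then protonation of the zinc enolate and equilibration to the trans isomer, comes back at 15.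

3. Step 8. What may go wrong: poor facial selectivity, with hydride delivered syn to the C7 alkenyl group, which would put the directed epoxide of step 9 on the wrong face. The fallback corrects the carbinol centre by inversion and sets out from 15. Reduction with NaBH4/CeCl3·7H2O gives (1R,6S,7R)-7-[(2,2-dimethyl-1,3-dioxan-5-ylidene)methyl]-6-isopropyl-3-{[(4-methoxybenzyl)oxy]methyl}cyclohept-2-en-1-ol F3. Mitsunobu reaction with 4-nitrobenzoic acid, PPh3 and diisopropyl azodicarboxylate gives the inverted (1S,6S,7R)-4-nitrobenzoate F4. Methanolysis with K2CO3 in MeOH comes back at 16.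

Further compounds
F1 | step 12 | (1S,2R,5S,6R)-6-[(2,2-dimethyl-1,3-dioxan-5-ylidene)methyl]-2-hydroxy-5-isopropyl-2-{[(4-methoxybenzyl)oxy]methyl}cyclohexane-1-carboxylic acid | COc1ccc(COC[C@@]2(O)CC[C@@H](C(C)C)[C@H](C=C3COC(C)(C)OC3)[C@@H]2C(=O)O)cc1
F2 | step 12 | (1S,2R,5S,6R)-2-hydroxy-6-[3-hydroxy-2-(hydroxymethyl)prop-1-en-1-yl]-5-isopropyl-2-{[(4-methoxybenzyl)oxy]methyl}cyclohexane-1-carboxylic acid | COc1ccc(COC[C@@]2(O)CC[C@@H](C(C)C)[C@H](C=C(CO)CO)[C@@H]2C(=O)O)cc1
F5 | step 7 | 2-iodo-6-{[(4-methoxybenzyl)oxy]methyl}cyclohepta-2,6-dien-1-one | O=C1C=C(COCc2ccc(OC)cc2)CCC=C1I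
F6 | step 7 | 2-[(2,2-dimethyl-1,3-dioxan-5-ylidene)methyl]-4,4,5,5-tetramethyl-1,3,2-dioxaborolane | CC1(C)OCC(=CB2OC(C)(C)C(C)(C)O2)CO1
F7 | step 7 | 2-[(2,2-dimethyl-1,3-dioxan-5-ylidene)methyl]-6-{[(4-methoxybenzyl)oxy]methyl}cyclohepta-2,6-dien-1-one | O=C1C=C(COCc2ccc(OC)cc2)CCC=C1C=C1COC(C)(C)OC1
F3 | step 8 | (1R,6S,7R)-7-[(2,2-dimethyl-1,3-dioxan-5-ylidene)methyl]-6-isopropyl-3-{[(4-methoxybenzyl)oxy]methyl}cyclohept-2-en-1-ol | O[C@H]1C=C(COCc2ccc(OC)cc2)CC[C@@H](C(C)C)[C@@H]1C=C1COC(C)(C)OC1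
F4 | step 8 | (1S,6S,7R)-7-[(2,2-dimethyl-1,3-dioxan-5-ylidene)methyl]-6-isopropyl-3-{[(4-methoxybenzyl)oxy]methyl}cyclohept-2-en-1-yl 4-nitrobenzoate | O=C(O[C@@H]1C=C(COCc2ccc(OC)cc2)CC[C@@H](C(C)C)[C@@H]1C=C1COC(C)(C)OC1)c1ccc([N+](=O)[O-])cc1
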